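**Retrosynthetic overview**
- Target ⇐ PMB removal and C9 acetylation ⇐ trans-fused α-methylene lactone ⇐ reduction/lactonisation of a ten-membered C6 enone that carries the C7 acrylate.
- C14 acyloxymethyl group ⇐ Negishi coupling of a C10 alkenyl triflate.
- Ten-membered ring ⇐ four-carbon ring expansion: retro-aldol cleavage of the C1–C6 bond of a cis-fused bicyclo[4.4.0] ketol, with the enolate trapped as the triflate (sets the 1(10)Z alkene; the 4Z alkene comes from the cyclohexenone).
- Bicyclic ketol ⇐ indium Barbier closure of ring D (C6–C7) on a β-diketone ⇐ aldol/oxidation joining 3-methylcyclohexenone (ring C) to a C7–C13 side chain.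
- Side chain ⇐ Morita–Baylis–Hillman/Appel on an anti aldol of O-PMB-glycolaldehyde and dimethoxyacetaldehyde (C8, C9). Ring order: ring C (purchased), ring D, ten-membered ring, lactone.

Assumption: the target is the isomer encoded by the SMILES (6R,7R,8S,9R; 1(10)Z,4Z; (2R)-2-methylbutanoate); locants C1–C15 below are the germacrane locants of the target.

**Step 1**
Reactants: 1 (4-methoxybenzyloxy)acetaldehyde; 2 dimethoxyacetaldehyde
Product: 3 (2R,3S)-3-hydroxy-4,4-dimethoxy-2-[(4-methoxybenzyl)oxy]butanal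
Conditions: D-proline (20 mol %), DMF, 4 °C, 1 added slowly to 2 (3 equiv)
Reagents that add atoms: none
Why: Proline enamine cross-aldol in which the enamine of 1 adds to the more electrophilic, poorly enolising aldehyde 2 through the Houk–List transition state, so D-proline gives the anti (2R,3S) aldol that carries C8 and C9 of the target.

**Step 2**
Reactants: 3
Product: 4 (2R,3S)-3-(tert-butyldimethylsilyloxy)-4,4-dimethoxy-2-[(4-methoxybenzyl)oxy]butanal
Conditions: TBSOTf, 2,6-lutidine, CH2Cl2, −78 °C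
Reagents that add atoms: tert-butyldimethylsilyl triflate, CC(C)(C)[Si](C)(C)OS(=O)(=O)C(F)(F)F
Why: Silyl ether formation at low temperature protects the C9 hydroxyl without β-elimination or epimerisation of the α-alkoxy aldehyde.

**Step 3**
Reactants: 4; 5 isopropyl acrylate
Product: 6 isopropyl (4S,5S)-5-(tert-butyldimethylsilyloxy)-3-hydroxy-6,6-dimethoxy-4-[(4-methoxybenzyl)oxy]-2-methylidenehexanoate (C3 epimers)
Conditions: 1,4-diazabicyclo[2.2.2]octane (0.5 equiv), neat 5 (5 equiv), 25 °C, 3 d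
Reagents that add atoms: none
Why: Morita–Baylis–Hillman reaction attaches the acrylate α-carbon (C11) to the aldehyde carbon (C7); the new carbinol centre is irrelevant because it is removed in step 4.

**Step 4**
Reactants: 6
Product: 7 isopropyl (2Z,4S,5S)-2-(bromomethyl)-5-(tert-butyldimethylsilyloxy)-6,6-dimethoxy-4-[(4-methoxybenzyl)oxy]hex-2-enoate
Conditions: CBr4, PPh3, CH2Cl2, 0 °C
Reagents that add atoms: tetrabromomethane, BrC(Br)(Br)Br
Why: Appel bromination of the Baylis–Hillman alcohol proceeds with allylic transposition (SN2′) to the thermodynamically preferred (Z)-2-(bromomethyl)enoate under neutral conditions.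

**Step 5**
Reactants: 7
Product: 8 isopropyl (2Z,4S,5S)-2-(bromomethyl)-5-(tert-butyldimethylsilyloxy)-4-[(4-methoxybenzyl)oxy]-6-oxohex-2-enoate
Conditions: LiBF4, MeCN/H2O (50:1), 40 °C
Reagents that add atoms: water, O
Why: Lewis-acid-assisted acetal hydrolysis unmasks the C10 aldehyde while the silyl ether, PMB ether and allylic bromide survive.

**Step 6**
Reactants: 8; 9 3-methylcyclohex-2-en-1-one
Product: 11 isopropyl (2Z,4S,5R)-2-(bromomethyl)-5-(tert-butyldimethylsilyloxy)-6-hydroxy-4-[(4-methoxybenzyl)oxy]-6-(4-methyl-2-oxocyclohex-3-en-1-yl)hex-2-enoate (epimers at C1 and C10), via lithium dienolate 10 (not isolated)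
Conditions: 9, LiN(iPr)2, THF, −78 °C; then 8, −78 °C, 10 min; AcOH quench at −78 °C
Reagents that add atoms: none
Why: Kinetic α′-deprotonation of 9 gives the cross-conjugated dienolate, which undergoes aldol addition to the aldehyde faster than it attacks the ester or the allylic bromide at −78 °C; the C1 and C10 centres formed here are erased in steps 7 to 9.

**Step 7**
Reactants: 11
Product: 12 isopropyl (2Z,4S,5S)-2-(bromomethyl)-5-(tert-butyldimethylsilyloxy)-4-[(4-methoxybenzyl)oxy]-6-(4-methyl-2-oxocyclohex-3-en-1-yl)-6-oxohex-2-enoate (β-diketone, largely enolised)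
Conditions: Dess–Martin periodinane, CH2Cl2, 0 to 25 °C
Reagents that add atoms: none
Why: Dess–Martin oxidation of the aldol gives the β-diketone, in which C1 is configurationally mobile through the enol before ring D is closed.

**Step 8**
Reactants: 12
Product: 14 isopropyl 2-[2-(tert-butyldimethylsilyloxy)-4a-hydroxy-3-[(4-methoxybenzyl)oxy]-6-methyl-1-oxo-1,2,3,4,4a,7,8,8a-octahydronaphthalen-4-yl]prop-2-enoate (cis-fused; 4a-OH, the C4 side chain, 3-OPMB, 2-OTBS and H-8a all on one face), via allylindium dibromide 13 (not isolated)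
Conditions: In powder, THF/H2O (1:1), 25 °C
Reagents that add atoms: none
Why: Intramolecular indium Barbier allylation in which the allylindium adds through its γ-carbon (C7) to the ring ketone C6 in a six-membered chair transition state; C7 is set by 1,2-induction from C8/C9 (side chain and C9 ether equatorial, C8 ether axial), and the mobile C1 settles in the cis-fused ketol.

**Step 9**
Reactants: 14
Product: 17 isopropyl 2-{(3Z,7E)-9-(tert-butyldimethylsilyloxy)-10-[(4-methoxybenzyl)oxy]-4-methyl-2-oxo-8-[(trifluoromethylsulfonyl)oxy]cyclodeca-3,7-dien-1-yl}prop-2-enoate (both ring alkenes ring-cis; C7–C9 configuration as in 14), via potassium alkoxide 15 (not isolated), via potassium enolate 16 (not isolated)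
Conditions: KN(SiMe3)2, THF, −78 °C; PhNTf2, −78 to −30 °C
Reagents that add atoms: N-phenylbis(trifluoromethanesulfonimide), O=S(=O)(N(c1ccccc1)S(=O)(=O)C(F)(F)F)C(F)(F)F
Why: Proposed new method: the tertiary C6 alkoxide 15 has its C1–C6 bond aligned with the C10 carbonyl, so anionic retro-aldol cleavage (not pericyclic) expands the six-membered ring by four carbons to the ten-membered enolate 16, whose C1=C10 geometry is fixed ring-cis because C2 is axial on ring D in the cis-fused chair, and PhNTf2 traps 16 on oxygen before re-closure or proton transfer, while the hindered isopropyl ester resists lactonisation by the alkoxide at −78 °C; the closest known reactions are the De Mayo retro-aldol ring expansion, the base-induced fragmentation of indium Barbier adducts of cyclic β-keto esters, and enol triflate formation from enolates with PhNTf2.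

**Step 10**
Reactants: 18 (R)-2-methylbutanoic acid
Product: 19 chloromethyl (2R)-2-methylbutanoate
Conditions: ClCH2OSO2Cl, NaHCO3, Bu4NHSO4 (cat.), CH2Cl2/H2O, 25 °C
Reagents that add atoms: chloromethyl chlorosulfate, ClCOS(Cl)(=O)=O
Why: Phase-transfer O-alkylation of the carboxylate gives the chloromethyl ester without touching the α-stereocentre.

**Step 11**
Reactants: 17; 19
Product: 21 isopropyl 2-{(3Z,7Z)-9-(tert-butyldimethylsilyloxy)-10-[(4-methoxybenzyl)oxy]-4-methyl-8-({[(2R)-2-methylbutanoyl]oxy}methyl)-2-oxocyclodeca-3,7-dien-1-yl}prop-2-enoate, via acyloxymethylzinc chloride 20 (not isolated)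
Conditions: 19, Zn dust, NaI (cat.), LiCl, THF/DMA, 40 °C; then 17, Pd2(dba)3 (2.5 mol %), tri(2-furyl)phosphine, 25 °C
Reagents that add atoms: none
Why: Negishi coupling in which the acyloxymethylzinc reagent transmetalates quickly to the alkenylpalladium formed from the triflate, so the C10–C14 bond forms with retention of alkene geometry before Heck cyclisation onto the acrylate can compete.

**Step 12**
Reactants: 21
Product: 23 9-hydroxy-8-O-(4-methoxybenzyl) lactone: the target skeleton with free 9-OH, 8-OPMB and the 14-(2R)-2-methylbutanoate, via C6 alcohol 22 (not isolated)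
Conditions: (R)-2-methyl-CBS-oxazaborolidine [(R)-1-methyl-3,3-diphenyltetrahydro-1H,3H-pyrrolo[1,2-c][1,3,2]oxazaborole], catecholborane, toluene, −78 °C; then HF·pyridine, THF, 0 to 25 °C
Reagents that add atoms: none
Why: Corey–Bakshi–Shibata reduction (alkenyl arm as the large group) gives the (6R) allylic alcohol by reagent control, and the acidic HF·pyridine treatment then closes the trans-fused α-methylene-γ-lactone with loss of isopropanol and cleaves the C9 silyl ether.

**Step 13**
Reactants: 23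
Product: 24 9-O-acetyl-8-O-(4-methoxybenzyl) lactone (the target carrying a PMB ether at O8)
Conditions: Ac2O, DMAP (cat.), pyridine, CH2Cl2, 0 °C
Reagents that add atoms: acetic anhydride, CC(=O)OC(C)=O
Why: DMAP-catalysed acetylation of the only free hydroxyl (C9) avoids any regioselectivity problem between O8 and O9.

**Step 14**
Reactants: 24
Product: 25 target, (6R,7R,8S,9R,1(10)Z,4Z)-9-acetoxy-8-hydroxy-14-[(2R)-2-methylbutanoyloxy]germacra-1(10),4,11(13)-trien-12,6-olide
Conditions: DDQ, CH2Cl2/pH 7 buffer (10:1), 0 °C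
Reagents that add atoms: none
Why: Oxidative PMB ether cleavage with DDQ frees the C8 hydroxyl under neutral conditions that leave the esters, the lactone and the alkenes untouched.

**Compound list**
1 | (4-methoxybenzyloxy)acetaldehyde (O-PMB-glycolaldehyde) | O=CCOCc1ccc(OC)cc1 | starting material
2 | dimethoxyacetaldehyde | COC(OC)C=O | starting material
3 | (2R,3S)-3-hydroxy-4,4-dimethoxy-2-[(4-methoxybenzyl)oxy]butanal | COC(OC)[C@@H](O)[C@@H](OCc1ccc(OC)cc1)C=O | intermediate
4 | (2R,3S)-3-(tert-butyldimethylsilyloxy)-4,4-dimethoxy-2-[(4-methoxybenzyl)oxy]butanal | COC(OC)[C@@H](O[Si](C)(C)C(C)(C)C)[C@@H](OCc1ccc(OC)cc1)C=O | intermediate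
5 | isopropyl acrylate | C=CC(=O)OC(C)C | starting material
6 | isopropyl (4S,5S)-5-(tert-butyldimethylsilyloxy)-3-hydroxy-6,6-dimethoxy-4-[(4-methoxybenzyl)oxy]-2-methylidenehexanoate (C3 epimers) | COC(OC)[C@@H](O[Si](C)(C)C(C)(C)C)[C@@H](OCc1ccc(OC)cc1)C(O)C(=C)C(=O)OC(C)C | intermediate
7 | isopropyl (2Z,4S,5S)-2-(bromomethyl)-5-(tert-butyldimethylsilyloxy)-6,6-dimethoxy-4-[(4-methoxybenzyl)oxy]hex-2-enoate | COC(OC)[C@@H](O[Si](C)(C)C(C)(C)C)[C@@H](OCc1ccc(OC)cc1)/C=C(\CBr)C(=O)OC(C)C | intermediate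
8 | isopropyl (2Z,4S,5S)-2-(bromomethyl)-5-(tert-butyldimethylsilyloxy)-4-[(4-methoxybenzyl)oxy]-6-oxohex-2-enoate | O=C[C@@H](O[Si](C)(C)C(C)(C)C)[C@@H](OCc1ccc(OC)cc1)/C=C(\CBr)C(=O)OC(C)C | intermediate
9 | 3-methylcyclohex-2-en-1-one | CC1=CC(=O)CCC1 | starting material
10 | lithium 5-methylcyclohexa-1,5-dien-1-olate (kinetic α′ dienolate of 9) | CC1=CC(O[Li])=CCC1 | intermediate
11 | isopropyl (2Z,4S,5R)-2-(bromomethyl)-5-(tert-butyldimethylsilyloxy)-6-hydroxy-4-[(4-methoxybenzyl)oxy]-6-(4-methyl-2-oxocyclohex-3-en-1-yl)hex-2-enoate (epimers at C1 and C10) | CC1=CC(=O)C(CC1)C(O)[C@@H](O[Si](C)(C)C(C)(C)C)[C@@H](OCc2ccc(OC)cc2)/C=C(\CBr)C(=O)OC(C)C | intermediate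
12 | isopropyl (2Z,4S,5S)-2-(bromomethyl)-5-(tert-butyldimethylsilyloxy)-4-[(4-methoxybenzyl)oxy]-6-(4-methyl-2-oxocyclohex-3-en-1-yl)-6-oxohex-2-enoate (β-diketone, enolised) | CC1=CC(=O)C(CC1)C(=O)[C@@H](O[Si](C)(C)C(C)(C)C)[C@@H](OCc2ccc(OC)cc2)/C=C(\CBr)C(=O)OC(C)C | intermediate
13 | allylindium dibromide formed from 12 (indium on C13) | CC1=CC(=O)C(CC1)C(=O)[C@@H](O[Si](C)(C)C(C)(C)C)[C@@H](OCc2ccc(OC)cc2)/C=C(\C[In](Br)Br)C(=O)OC(C)C | intermediate
14 | cis-fused bicyclic ketol, isopropyl 2-[2-(tert-butyldimethylsilyloxy)-4a-hydroxy-3-[(4-methoxybenzyl)oxy]-6-methyl-1-oxo-1,2,3,4,4a,7,8,8a-octahydronaphthalen-4-yl]prop-2-enoate (4a-OH, C4 side chain, 3-OPMB, 2-OTBS and H-8a cis) | CC1=C[C@]2(O)[C@H](CC1)C(=O)[C@@H](O[Si](C)(C)C(C)(C)C)[C@@H](OCc3ccc(OC)cc3)[C@H]2C(=C)C(=O)OC(C)C | intermediate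
15 | potassium C6 alkoxide of 14 | CC1=C[C@]2([O-])[C@H](CC1)C(=O)[C@@H](O[Si](C)(C)C(C)(C)C)[C@@H](OCc3ccc(OC)cc3)[C@H]2C(=C)C(=O)OC(C)C.[K+] | intermediate
16 | ring-expanded potassium C10 enolate (ten-membered ring, C1=C10 ring-cis, C6 ketone) | O=C1/C=C(/C)CC/C=C(/[O-])[C@@H](O[Si](C)(C)C(C)(C)C)[C@@H](OCc2ccc(OC)cc2)[C@H]1C(=C)C(=O)OC(C)C.[K+] | intermediate
17 | isopropyl 2-{(3Z,7E)-9-(tert-butyldimethylsilyloxy)-10-[(4-methoxybenzyl)oxy]-4-methyl-2-oxo-8-[(trifluoromethylsulfonyl)oxy]cyclodeca-3,7-dien-1-yl}prop-2-enoate | O=C1/C=C(/C)CC/C=C(/OS(=O)(=O)C(F)(F)F)[C@@H](O[Si](C)(C)C(C)(C)C)[C@@H](OCc2ccc(OC)cc2)[C@H]1C(=C)C(=O)OC(C)C | intermediate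
18 | (R)-2-methylbutanoic acid | OC(=O)[C@H](C)CC | starting material
19 | chloromethyl (2R)-2-methylbutanoate | ClCOC(=O)[C@H](C)CC | intermediate
20 | {[(2R)-2-methylbutanoyl]oxy}methylzinc chloride | Cl[Zn]COC(=O)[C@H](C)CC | intermediate
21 | isopropyl 2-{(3Z,7Z)-9-(tert-butyldimethylsilyloxy)-10-[(4-methoxybenzyl)oxy]-4-methyl-8-({[(2R)-2-methylbutanoyl]oxy}methyl)-2-oxocyclodeca-3,7-dien-1-yl}prop-2-enoate | O=C1/C=C(/C)CC/C=C(/COC(=O)[C@H](C)CC)[C@@H](O[Si](C)(C)C(C)(C)C)[C@@H](OCc2ccc(OC)cc2)[C@H]1C(=C)C(=O)OC(C)C | intermediate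
22 | (6R) allylic alcohol from 21 (C6 hydroxyl, isopropyl ester and 9-OTBS still in place) | O[C@@H]1/C=C(/C)CC/C=C(/COC(=O)[C@H](C)CC)[C@@H](O[Si](C)(C)C(C)(C)C)[C@@H](OCc2ccc(OC)cc2)[C@H]1C(=C)C(=O)OC(C)C | intermediate
23 | 9-hydroxy-8-O-(4-methoxybenzyl) germacranolide (trans-fused 6,12-lactone, 14-(2R)-2-methylbutanoate) | C=C1C(=O)O[C@@H]2/C=C(/C)CC/C=C(/COC(=O)[C@H](C)CC)[C@@H](O)[C@@H](OCc3ccc(OC)cc3)[C@@H]12 | intermediate
24 | 9-O-acetyl-8-O-(4-methoxybenzyl) germacranolide | C=C1C(=O)O[C@@H]2/C=C(/C)CC/C=C(/COC(=O)[C@H](C)CC)[C@@H](OC(C)=O)[C@@H](OCc3ccc(OC)cc3)[C@@H]12 | intermediate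
25 | (6R,7R,8S,9R,1(10)Z,4Z)-9-acetoxy-8-hydroxy-14-[(2R)-2-methylbutanoyloxy]germacra-1(10),4,11(13)-trien-12,6-olide | C=C1C(=O)O[C@@H]2/C=C(/C)CC/C=C(/COC(=O)[C@H](C)CC)[C@@H](OC(C)=O)[C@@H](O)[C@@H]12 | target

**Step count**
Total: 14 steps. Longest linear sequence: 13 steps (steps 1–9 and 11–14, from 1 to 25); step 10 is a one-step side branch.

**Three steps most likely to fail, with fallbacks**

Step 9 (the new ring expansion with triflate trapping). The alkoxide may lactonise or re-close, or the enolate may form with the wrong geometry. Fallback from 14 back to 17, using known chemistry: treat 14 with 1,8-diazabicyclo[5.4.0]undec-7-ene in CH2Cl2 (base-catalysed retro-aldol, the fragmentation used in known Barbier/retro-aldol ring enlargements) and isolate the ten-membered 1,5-diketone F1. Then deprotonate F1 kinetically at C1 with LiN(SiMe3)2 at −78 °C and triflate on oxygen with PhNTf2 (standard enol triflate synthesis) to give 17; geometric isomers are separated if both form.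

Step 8 (indium Barbier on the enolised β-diketone). The acidic enol, attack of C13 on the C10 ketone, or poor control at C7 could spoil it. Fallback from 11 back to 14: run the indium Barbier cyclisation (In powder, THF/H2O) on aldol adduct 11 itself, where there is no enol and no second ketone, to give the bicyclic 6,10-diol F2. Then oxidise the secondary C10 carbinol of F2 with Dess–Martin periodinane to reach 14, and equilibrate C1 (now α to the ketone) to the cis-fused isomer with Et3N.

Step 11 (Negishi coupling next to an acrylate). Heck cyclisation of the alkenylpalladium onto the acrylate, or sluggish zinc insertion, could intervene. Fallback from 17 back to 21, without an alkenylpalladium intermediate: Nozaki–Hiyama–Kishi hydroxymethylation (CrCl2, NiCl2 cat., paraformaldehyde, DMF) converts the triflate into the allylic alcohol F3. Steglich esterification of F3 with acid 18 (DCC, DMAP, CH2Cl2) then gives 21.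

**Further compounds**
F1 | step 9 | isopropyl 2-{(3Z)-9-(tert-butyldimethylsilyloxy)-10-[(4-methoxybenzyl)oxy]-4-methyl-2,8-dioxocyclodec-3-en-1-yl}prop-2-enoate (ten-membered 1,5-diketone) | O=C1/C=C(/C)CCCC(=O)[C@@H](O[Si](C)(C)C(C)(C)C)[C@@H](OCc2ccc(OC)cc2)[C@H]1C(=C)C(=O)OC(C)C
F2 | step 8 | cis-fused bicyclic 6,10-diol, isopropyl 2-[2-(tert-butyldimethylsilyloxy)-1,4a-dihydroxy-3-[(4-methoxybenzyl)oxy]-6-methyl-1,2,3,4,4a,7,8,8a-octahydronaphthalen-4-yl]prop-2-enoate (C10 epimers) | CC1=C[C@]2(O)[C@H](CC1)C(O)[C@@H](O[Si](C)(C)C(C)(C)C)[C@@H](OCc3ccc(OC)cc3)[C@H]2C(=C)C(=O)OC(C)C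
F3 | step 11 | isopropyl 2-{(3Z,7Z)-9-(tert-butyldimethylsilyloxy)-8-(hydroxymethyl)-10-[(4-methoxybenzyl)oxy]-4-methyl-2-oxocyclodeca-3,7-dien-1-yl}prop-2-enoate | O=C1/C=C(/C)CC/C=C(/CO)[C@@H](O[Si](C)(C)C(C)(C)C)[C@@H](OCc2ccc(OC)cc2)[C@H]1C(=C)C(=O)OC(C)C
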